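Late in the autumn run the curve crowds towards full conversion, with 96.0 % at 3.00 d, so the examination starts at the middle.

| setting | midnight | autumn | winter | flask |
|---|---|---|---|---|
| starting material | 40 mM | 40 mM | 20 mM | 40 mM |
| second substrate | 80 mM | 80 mM | 80 mM | 80.0 mM |
| free catalyst | 13 µM | 30 µM | 20 µM | 20 µM |
| remark | run made earlier | run made earlier | run made earlier |  |

| run | time / d | target / % |
|---|---|---|
| midnight | 0.250 | 7.1 |
| midnight | 0.417 | 13.0 |
| midnight | 0.625 | 18.5 |
| midnight | 1.04 | 29.8 |
| midnight | 1.67 | 46.4 |
| midnight | 3.00 | 71.6 |
| autumn | 0.500 | 31.2 |
| autumn | 1.04 | 58.6 |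
| autumn | 1.67 | 78.7 |
| autumn | 2.08 | 87.0 |
| autumn | 2.50 | 92.2 |
| autumn | 3.00 | 96.0 |
| winter | 0.250 | 13.2 |
| winter | 0.417 | 19.5 |
| winter | 0.833 | 38.0 |
| winter | 1.67 | 66.0 |
| winter | 3.00 | 89.0 |

(readings scatter by 0.5 percentage points)

* apparent order in free catalyst when 50 % of the starting material are converted (percent change of the rate of making target for one percent more free catalyst charged)

- the numbers in the tables scatter with a standard deviation of 0.5 percentage points

*When would the order be exactly one?* If every step ran through the catalyst, more catalyst would merely speed up the clock. Runs with equal charges of the other species would then reach equal conversion at an equal product of catalyst and time.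

*Read that product.* Interpolating the logarithm of what is left, as for a decay, I get 1.82 d to 50 % in the midnight run and 0.839 d in the autumn run. The products are 2.04 M·s and 2.18 M·s. Call this, free catalyst charged times the time to 50 % conversion, the catalyst time.

*Is the gap just scatter?* Hardly: the autumn value is larger by 6.68 %, while a reading's scatter shifts a time by roughly 1.00 %, so something seems to run on the wall clock, not the catalyst clock.

*Your number?* The correction is 0.0774, so my order is 0.923. For this flask, catalyst time 2.11 M·s puts 50 % at 1.22 d.

The forecast, reading crossing times and local slopes together, gives 0.85, which is lower than mine: “The order is therefore slightly below one”.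

The simulation gives 0.88, so the forecast held.

    starting material + free catalyst ⇌ catalyst intermediate A (K = 30.0 M⁻¹, k = 1.30 M⁻¹ s⁻¹)
    catalyst intermediate A → free catalyst + target (k = 0.0660 s⁻¹)
    2 second substrate → homo dimer (k = 3.00 × 10⁻⁵ M⁻¹ s⁻¹)
    catalyst intermediate B → free catalyst + second product (k = 0.00740 s⁻¹)
    second substrate + free catalyst ⇌ catalyst intermediate B (K = 23.0 M⁻¹, k = 0.540 M⁻¹ s⁻¹)

This flask reaches 50 % at 1.23 d, a catalyst time of 2.13 M·s, and the part of the order missing from one, 0.120, stands beside 0.12, the percent change of the rate for one percent more on the homo dimer rate constant. That step has no catalyst in it, its first half-life for second substrate at the charge being 2.41 d, and after 3.00 d homo dimer holds 0.0374 M of second substrate, more than the 15.1 mM of second product.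

(The earlier runs and the new flask are calculated for substances that don't exist, noise included.)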